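**Plan**
1. Retrosynthesis: remove the benzyl ester and one methyl ether, then cut the bond between the exocyclic CH2 on chromone C2 and C2 of the benzoate ring. The chromone is cut further at O1–C2/C2–C3 (cyclodehydration, Claisen) and at the aryl–acyl bond (Hoesch), leading back to 5-heptylresorcinol.
2. Enabling feature: the benzoic acid ring carries OH at C3 and C6, para to each other, so it is a hydroquinone. In its quinone form (ester at C1), the only CH that is β to both a ring carbonyl and the ester is the carbon that must bear the CH2.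
3. The CH2 is the 2-methyl group of the γ-pyrone ring, the vinylogous α-position of the C4 carbonyl. O-silylation turns it into a nucleophilic exocyclic methylidene, and after C–C bond formation the quinone ring re-aromatises to the hydroquinone, so the union is redox-neutral.
4. Forward order: the pyrone ring is closed on the resorcinol (steps 1–2), the quinone is made from 2,4,5-trimethoxybenzoic acid (steps 3–4), the halves are joined (step 5), and the benzyl and methyl groups are removed (step 6).
5. Stereochemistry: the target has no stereocentre and no stereogenic double bond, so nothing has to be controlled.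

Key step: step 5

Remark: the target is achiral, so "single enantiomer" places no demand on the route. 5-Heptylresorcinol and 2,4,5-trimethoxybenzoic acid are taken as commercially available.

**Route**

Step 1
Reactants: 1 5-heptylbenzene-1,3-diol
Product: 3 1-(2-heptyl-4,6-dihydroxyphenyl)ethan-1-one, via ketiminium chloride 2 (not isolated)
Conditions: MeCN, ZnCl2, HCl (g), Et2O, 0 °C → rt; then H2O, reflux
Reagents that add atoms: acetonitrile CC#N; water O
Why: Houben–Hoesch acylation should occur at C4 of the resorcinol (ortho to one OH, para to the other), the site acylated in 5-alkylresorcinols such as orcinol, and hydrolysis of the ketiminium salt gives the ketone.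

Step 2
Reactants: 3 1-(2-heptyl-4,6-dihydroxyphenyl)ethan-1-one
Product: 5 5-heptyl-7-hydroxy-2-methyl-4H-chromen-4-one, via 1,3-diketone 4 (not isolated)
Conditions: LiHMDS (4.2 equiv), THF, −78 → 0 °C; EtOAc (3 equiv), 0 °C → rt; aq. HCl; then cat. H2SO4, AcOH, 95 °C
Reagents that add atoms: ethyl acetate CCOC(C)=O
Why: Claisen condensation of the lithium polyanion (two phenoxides plus the methyl ketone enolate) with ethyl acetate should give the 1,3-diketone, which closes to the γ-pyrone by acid-catalysed cyclodehydration through the ortho OH, as in the diketone route to chromones.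

Step 3
Reactants: 6 2,4,5-trimethoxybenzoic acid
Product: 7 benzyl 2,4,5-trimethoxybenzoate
Conditions: BnBr, K2CO3, DMF, rt
Reagents that add atoms: benzyl bromide BrCc1ccccc1
Why: SN2 O-alkylation of the carboxylate gives an ester that can later be removed without saponifying a doubly ortho-substituted benzoate.

Step 4
Reactants: 7 benzyl 2,4,5-trimethoxybenzoate
Product: 8 benzyl 4-methoxy-3,6-dioxocyclohexa-1,4-diene-1-carboxylate
Conditions: CAN (2.5 equiv), MeCN/H2O, 0 °C, short contact; extract (CH2Cl2), dry, use at once
Reagents that add atoms: water O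
Why: CAN oxidative demethylation of the para pair of methoxy groups (C2 and C5) should give the p-quinone and leave the C4 methoxy group, as in the standard conversion of 1,2,4-trimethoxyarenes into 2-methoxy-1,4-benzoquinones.

Step 5
Reactants: 5 5-heptyl-7-hydroxy-2-methyl-4H-chromen-4-one; 8 benzyl 4-methoxy-3,6-dioxocyclohexa-1,4-diene-1-carboxylate
Product: 11 benzyl 2-[(5-heptyl-7-hydroxy-4-oxo-4H-chromen-2-yl)methyl]-3,6-dihydroxy-4-methoxybenzoate, via bis-silyl dienol ether 9 (not isolated), via bis-silylated adduct 10 (not isolated)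
Conditions: 5, TBSOTf (2.3 equiv), Et3N (3 equiv), CH2Cl2, 0 °C → rt; pentane, filter, concentrate; 8 (0.85 equiv), CH2Cl2, −78 → −20 °C; then KHF2, MeOH, rt
Reagents that add atoms: none
Why: Proposed new method: O-silylation of the pyrone carbonyl gives a 4-silyloxybenzopyrylium ion whose 2-methyl group is deprotonated by Et3N to the 2-methylidene-2H-chromene 9 (a vinylogous silyl enol ether and a ring enol ether in one), its exocyclic CH2 adds to C2 of quinone 8, silyl transfer from the re-formed pyrylium ion to the β-keto ester enolate restores the chromone, and tautomerisation of the cyclohexadienone gives the hydroquinone 10. The closest known reaction types are the Mukaiyama–Michael addition of silyl enol ethers and silyl ketene acetals to 2-alkoxycarbonyl-1,4-benzoquinones (attack at the ring CH next to the ester carbon, then aromatisation) and the vinylogous Mukaiyama reactions of silyl dienol ethers; the untested element is a γ-pyrone-derived methylidene dienol ether as the donor. No ring is closed and no stereocentre is formed. On the donor, CH2 rather than C3 should react because only attack through CH2 regenerates the aromatic pyrylium ring; on the quinone, C2 is the only CH that is β to both the C6 carbonyl and the ester, whereas C5 is the electron-rich β-carbon of the MeO–C4=C5 enol ether and C4 is blocked by OMe. A competing [4+2] addition across C1=C2 would form the same C–C bond and its adduct should open to 10 by retro-aldol on desilylation; adding 8 as the limiting component to 9 at −78 °C keeps unreacted quinone from oxidising the product hydroquinone, and KHF2 then removes both silyl groups.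

Step 6
Reactants: 11 benzyl 2-[(5-heptyl-7-hydroxy-4-oxo-4H-chromen-2-yl)methyl]-3,6-dihydroxy-4-methoxybenzoate
Product: 12 2-[(5-heptyl-7-hydroxy-4-oxo-4H-chromen-2-yl)methyl]-3,4,6-trihydroxybenzoic acid
Conditions: BBr3 (8 equiv), pentamethylbenzene (3 equiv), CH2Cl2, −78 → 0 °C; H2O quench at 0 °C
Reagents that add atoms: none
Why: Lewis-acid dealkylation with BBr3 should cleave the benzyl ester and the methyl ether next to a free OH (through its aryl borate) in the cold, pentamethylbenzene traps the benzyl group so the electron-rich rings are not C-benzylated, and the low temperature should spare the decarboxylation-prone acid.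

**Compound list**
1 | 5-heptylbenzene-1,3-diol (5-heptylresorcinol) | CCCCCCCc1cc(O)cc(O)c1 | starting material
2 | 1-(2-heptyl-4,6-dihydroxyphenyl)ethan-1-iminium chloride | CCCCCCCc1cc(O)cc(O)c1C(C)=[NH2+].[Cl-] | intermediate
3 | 1-(2-heptyl-4,6-dihydroxyphenyl)ethan-1-one | CCCCCCCc1cc(O)cc(O)c1C(C)=O | intermediate
4 | 1-(2-heptyl-4,6-dihydroxyphenyl)butane-1,3-dione | CCCCCCCc1cc(O)cc(O)c1C(=O)CC(C)=O | intermediate
5 | 5-heptyl-7-hydroxy-2-methyl-4H-chromen-4-one | CCCCCCCc1cc(O)cc2oc(C)cc(=O)c12 | intermediate
6 | 2,4,5-trimethoxybenzoic acid | OC(=O)c1cc(OC)c(OC)cc1OC | starting material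
7 | benzyl 2,4,5-trimethoxybenzoate | O=C(OCc1ccccc1)c1cc(OC)c(OC)cc1OC | intermediate
8 | benzyl 4-methoxy-3,6-dioxocyclohexa-1,4-diene-1-carboxylate | O=C(OCc1ccccc1)C1=CC(=O)C(OC)=CC1=O | intermediate
9 | 4,7-bis[(tert-butyldimethylsilyl)oxy]-5-heptyl-2-methylidene-2H-chromene | CCCCCCCc1cc(O[Si](C)(C)C(C)(C)C)cc2OC(=C)C=C(O[Si](C)(C)C(C)(C)C)c12 | intermediate
10 | benzyl 6-[(tert-butyldimethylsilyl)oxy]-2-({7-[(tert-butyldimethylsilyl)oxy]-5-heptyl-4-oxo-4H-chromen-2-yl}methyl)-3-hydroxy-4-methoxybenzoate | CCCCCCCc1cc(O[Si](C)(C)C(C)(C)C)cc2oc(Cc3c(O)c(OC)cc(O[Si](C)(C)C(C)(C)C)c3C(=O)OCc4ccccc4)cc(=O)c12 | intermediate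
11 | benzyl 2-[(5-heptyl-7-hydroxy-4-oxo-4H-chromen-2-yl)methyl]-3,6-dihydroxy-4-methoxybenzoate | CCCCCCCc1cc(O)cc2oc(Cc3c(O)c(OC)cc(O)c3C(=O)OCc4ccccc4)cc(=O)c12 | intermediate
12 | 2-[(5-heptyl-7-hydroxy-4-oxo-4H-chromen-2-yl)methyl]-3,4,6-trihydroxybenzoic acid | CCCCCCCc1cc(O)cc2oc(Cc3c(O)c(O)cc(O)c3C(=O)O)cc(=O)c12 | target

**Count**
Total steps: 6. Longest linear sequence: 4 steps (1 → 2 → 5 → 6, or 3 → 4 → 5 → 6).

**Steps most likely to fail**

Step 5 (Proposed new method). What may go wrong: electron transfer between the electron-rich dienol ether and the quinone in place of polar C–C bond formation, incomplete enol silylation next to the peri heptyl group, or oxidation of the product hydroquinone by unreacted quinone. The fallback sets out from 8 and 3 and comes back to the route at 12; it makes the CH2–aryl bond with a small, known donor and closes the pyrone ring last.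
- Quinone 8 is treated with 1-(tert-butyldimethylsilyloxy)-1-methoxyethene (CH2Cl2, −78 °C), the known Mukaiyama–Michael addition of a silyl ketene acetal to an alkoxycarbonylquinone. This should give benzyl 6-[(tert-butyldimethylsilyl)oxy]-3-hydroxy-4-methoxy-2-(2-methoxy-2-oxoethyl)benzoate F1.
- F1 is desilylated (KHF2, MeOH) to benzyl 3,6-dihydroxy-4-methoxy-2-(2-methoxy-2-oxoethyl)benzoate F2 and O-methylated (MeI, K2CO3, acetone) to benzyl 3,4,6-trimethoxy-2-(2-methoxy-2-oxoethyl)benzoate F3.
- Crossed Claisen condensation of the polyanion of 3 (LiHMDS, THF, as in step 2) with the unhindered aliphatic ester of F3 should give benzyl 2-[4-(2-heptyl-4,6-dihydroxyphenyl)-2,4-dioxobutyl]-3,4,6-trimethoxybenzoate F4.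
- Cyclodehydration (cat. TsOH, toluene, 80 °C) should give benzyl 2-[(5-heptyl-7-hydroxy-4-oxo-4H-chromen-2-yl)methyl]-3,4,6-trimethoxybenzoate F5.
- BBr3/pentamethylbenzene (CH2Cl2, −78 °C → rt) should then give 12.

Step 4. What may go wrong: slow oxidation of the ester-deactivated ring, and addition of water to the very electrophilic ester-quinone followed by over-oxidation. The fallback sets out from 6 and comes back at 8; it oxidises a phenol instead of a trimethoxyarene.
- BCl3 (CH2Cl2, 0 °C) should cleave only the methyl ether ortho to the carboxyl group (chelation control) to give 2-hydroxy-4,5-dimethoxybenzoic acid F6.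
- Carboxylate-selective benzylation (BnBr, KHCO3, DMF) should give benzyl 2-hydroxy-4,5-dimethoxybenzoate F7.
- Oxidative demethylation of this p-methoxyphenol with PhI(OAc)2 (MeCN/H2O, 0 °C, short contact) should give 8.

Step 6. What may go wrong: Friedel–Crafts C-benzylation of the hydroquinone ring during the Lewis-acid cleavage, or protodecarboxylation of the electron-rich salicylic acid in the HBr-containing mixture. The fallback sets out from 11 and comes back at 12; it removes the ester reductively before any Lewis acid is used.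
- Hydrogenolysis (H2, 1 atm, Pd/C, EtOAc, rt) should give 2-[(5-heptyl-7-hydroxy-4-oxo-4H-chromen-2-yl)methyl]-3,6-dihydroxy-4-methoxybenzoic acid F8.
- The single remaining methyl ether is then cleaved with BBr3 (CH2Cl2, −78 → 0 °C) to give 12.

**Further compounds**
F1 | step 5 | benzyl 6-[(tert-butyldimethylsilyl)oxy]-3-hydroxy-4-methoxy-2-(2-methoxy-2-oxoethyl)benzoate | COC(=O)Cc1c(O)c(OC)cc(O[Si](C)(C)C(C)(C)C)c1C(=O)OCc2ccccc2
F2 | step 5 | benzyl 3,6-dihydroxy-4-methoxy-2-(2-methoxy-2-oxoethyl)benzoate | COC(=O)Cc1c(O)c(OC)cc(O)c1C(=O)OCc2ccccc2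
F3 | step 5 | benzyl 3,4,6-trimethoxy-2-(2-methoxy-2-oxoethyl)benzoate | COC(=O)Cc1c(OC)c(OC)cc(OC)c1C(=O)OCc2ccccc2
F4 | step 5 | benzyl 2-[4-(2-heptyl-4,6-dihydroxyphenyl)-2,4-dioxobutyl]-3,4,6-trimethoxybenzoate | CCCCCCCc1cc(O)cc(O)c1C(=O)CC(=O)Cc2c(OC)c(OC)cc(OC)c2C(=O)OCc3ccccc3
F5 | step 5 | benzyl 2-[(5-heptyl-7-hydroxy-4-oxo-4H-chromen-2-yl)methyl]-3,4,6-trimethoxybenzoate | CCCCCCCc1cc(O)cc2oc(Cc3c(OC)c(OC)cc(OC)c3C(=O)OCc4ccccc4)cc(=O)c12
F6 | step 4 | 2-hydroxy-4,5-dimethoxybenzoic acid | OC(=O)c1cc(OC)c(OC)cc1O
F7 | step 4 | benzyl 2-hydroxy-4,5-dimethoxybenzoate | O=C(OCc1ccccc1)c1cc(OC)c(OC)cc1O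
F8 | step 6 | 2-[(5-heptyl-7-hydroxy-4-oxo-4H-chromen-2-yl)methyl]-3,6-dihydroxy-4-methoxybenzoic acid | CCCCCCCc1cc(O)cc2oc(Cc3c(O)c(OC)cc(O)c3C(=O)O)cc(=O)c12
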